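**Retrosynthetic overview**
1. The pyranone ring, the only ring made, is closed last: O1–C2 by intramolecular Mitsunobu etherification of a 2'-hydroxy-α-(hydroxymethyl)deoxybenzoin.
2. C4–C4a: a geranylated bis-MOM resorcinyl-lithium (from 4,6-dibromoresorcinol and geranyl bromide) adds to an α-aryl-β-silyloxy aldehyde, then oxidation.
3. The aldehyde carbon C4 comes from ozonolysis of the E-propenyl group left by the key step; the former lactate carbinol carbon leaves as acetaldehyde.
4. Key step: aromatic Claisen [3,3] rearrangement of an (R,E)-allyl aryl ether forms C3–C1' and sets C3 by 1,3-chirality transfer.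
5. The allyl aryl ether comes from ethyl (S)-lactate: Mitsunobu inversion with resorcinol mono-MOM ether, DIBAL/Wittig, DIBAL, TBS.

Assumption: 3-(methoxymethoxy)phenol and 4,6-dibromoresorcinol are bought as catalogue compounds.

**Route**

Step 1
Reactants: 1 4,6-dibromobenzene-1,3-diol
Product: 2 1,5-dibromo-2,4-bis(methoxymethoxy)benzene
Conditions: MOMCl (2.5 equiv), i-Pr2NEt, CH2Cl2, 0 °C → rt
Reagents that add atoms: chloromethyl methyl ether, COCCl
Why: O-alkylation of both phenols (Williamson-type acetal formation) gives ethers that survive and stabilise the later ortho-aryllithiums; no stereocentre.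

Step 2
Reactants: 2 1,5-dibromo-2,4-bis(methoxymethoxy)benzene; 3 (2E)-1-bromo-3,7-dimethylocta-2,6-diene (geranyl bromide)
Product: 5 1-bromo-5-[(2E)-3,7-dimethylocta-2,6-dien-1-yl]-2,4-bis(methoxymethoxy)benzene, via aryllithium 4 (not isolated)
Conditions: n-BuLi (1.0 equiv), THF, −78 °C; CuBr·SMe2 (10 mol %), then 3, −78 → 0 °C
Reagents that add atoms: none
Why: Bromine–lithium exchange stops after one bromine at −78 °C, and the OMOM-chelated aryllithium is allylated at the primary carbon of geranyl bromide under copper catalysis (SN2 cross-coupling), which keeps the 2E olefin.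

Step 3
Reactants: 6 ethyl (2S)-2-hydroxypropanoate (ethyl (S)-lactate); 7 3-(methoxymethoxy)phenol
Product: 8 ethyl (2R)-2-[3-(methoxymethoxy)phenoxy]propanoate
Conditions: PPh3, DIAD, THF, 0 °C → rt
Reagents that add atoms: none
Why: Mitsunobu etherification: the phenol displaces the activated secondary hydroxyl by SN2 with inversion, turning the bought (S) centre into the (R) aryl ether.

Step 4
Reactants: 8 ethyl (2R)-2-[3-(methoxymethoxy)phenoxy]propanoate; 9 ethyl (triphenylphosphoranylidene)acetate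
Product: 11 ethyl (2E,4R)-4-[3-(methoxymethoxy)phenoxy]pent-2-enoate, via aldehyde 10 (not isolated)
Conditions: DIBAL-H (1.05 equiv), CH2Cl2, −78 °C; then 9, −78 °C → rt
Reagents that add atoms: none
Why: DIBAL-H stops at the aluminium hemiacetal at −78 °C, and the α-aryloxy aldehyde it releases is trapped in the same flask by the stabilised ylide (E-selective Wittig olefination), so the epimerisable aldehyde is never isolated and the (R) centre is unchanged.

Step 5
Reactants: 11 ethyl (2E,4R)-4-[3-(methoxymethoxy)phenoxy]pent-2-enoate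
Product: 12 (2E,4R)-4-[3-(methoxymethoxy)phenoxy]pent-2-en-1-ol
Conditions: DIBAL-H (2.2 equiv), CH2Cl2, −78 °C; Rochelle salt work-up
Reagents that add atoms: none
Why: 1,2-Reduction of the enoate by DIBAL-H gives the E-allylic alcohol; aryl ether, MOM group and stereocentre are inert at −78 °C.

Step 6
Reactants: 12 (2E,4R)-4-[3-(methoxymethoxy)phenoxy]pent-2-en-1-ol
Product: 13 tert-butyl(dimethyl){[(2E,4R)-4-[3-(methoxymethoxy)phenoxy]pent-2-en-1-yl]oxy}silane
Conditions: TBSCl, imidazole, CH2Cl2, rt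
Reagents that add atoms: tert-butyldimethylsilyl chloride, CC(C)(C)[Si](C)(C)Cl
Why: Silylation of the primary alcohol masks the future C2 oxygen through rearrangement, methylation, ozonolysis and organolithium addition.

Step 7
Reactants: 13 tert-butyl(dimethyl){[(2E,4R)-4-[3-(methoxymethoxy)phenoxy]pent-2-en-1-yl]oxy}silane
Product: 15 2-[(2S,3E)-1-(tert-butyldimethylsilyloxy)pent-3-en-2-yl]-5-(methoxymethoxy)phenol, via ortho-dienone 14 (not isolated)
Conditions: Eu(fod)3 (10 mol %, achiral), CHCl3, 50 °C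
Reagents that add atoms: none
Why: Aromatic Claisen rearrangement ([3,3]-sigmatropic, Lewis-acid accelerated) through a chair transition state with the methyl group pseudo-equatorial bonds the ring carbon para to OMOM to the alkene terminus on the face from which the oxygen leaves, so the (R) C–O centre is traded for the (S) benzylic centre and an E-propenyl group (1,3-chirality transfer); the dienone enolises at once, and the minor isomer from attack between the two oxygens is removed by chromatography.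

Step 8
Reactants: 15 2-[(2S,3E)-1-(tert-butyldimethylsilyloxy)pent-3-en-2-yl]-5-(methoxymethoxy)phenol
Product: 16 tert-butyl{[(2S,3E)-2-[2-methoxy-4-(methoxymethoxy)phenyl]pent-3-en-1-yl]oxy}dimethylsilane
Conditions: MeI, K2CO3, acetone, 50 °C
Reagents that add atoms: iodomethane, CI
Why: Williamson methylation of the only free phenol installs the 2'-methoxy group; the benzylic C–H is not acidic enough for K2CO3, so the new centre is safe.

Step 9
Reactants: 16 tert-butyl{[(2S,3E)-2-[2-methoxy-4-(methoxymethoxy)phenyl]pent-3-en-1-yl]oxy}dimethylsilane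
Product: 18 (2S)-3-(tert-butyldimethylsilyloxy)-2-[2-methoxy-4-(methoxymethoxy)phenyl]propanal, via ozonide 17 (not isolated)
Conditions: O3, CH2Cl2, −78 °C (Sudan Red 7B end point); PPh3, −78 → 0 °C; used crude
Reagents that add atoms: ozone, [O-][O+]=O
Why: Ozone adds to the 1,2-disubstituted alkene far faster than to the arene, and reductive work-up (ozonolysis) cuts out the former lactate carbinol carbon as acetaldehyde, leaving C4 as an aldehyde that is kept cold and used crude so the α-aryl centre does not epimerise.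

Step 10
Reactants: 5 1-bromo-5-[(2E)-3,7-dimethylocta-2,6-dien-1-yl]-2,4-bis(methoxymethoxy)benzene; 18 (2S)-3-(tert-butyldimethylsilyloxy)-2-[2-methoxy-4-(methoxymethoxy)phenyl]propanal
Product: 20 (2S)-3-(tert-butyldimethylsilyloxy)-1-{5-[(2E)-3,7-dimethylocta-2,6-dien-1-yl]-2,4-bis(methoxymethoxy)phenyl}-2-[2-methoxy-4-(methoxymethoxy)phenyl]propan-1-ol (both C1 epimers), via aryllithium 19 (not isolated)
Conditions: 5, n-BuLi (1.05 equiv), THF, −78 °C; then crude 18 in THF, −78 °C; H2O quench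
Reagents that add atoms: none
Why: A second bromine–lithium exchange gives the OMOM-stabilised aryllithium, whose 1,2-addition to the aldehyde at −78 °C outruns enolisation; the new carbinol centre forms as an epimer mixture that does not matter because it is oxidised next.

Step 11
Reactants: 20 (2S)-3-(tert-butyldimethylsilyloxy)-1-{5-[(2E)-3,7-dimethylocta-2,6-dien-1-yl]-2,4-bis(methoxymethoxy)phenyl}-2-[2-methoxy-4-(methoxymethoxy)phenyl]propan-1-ol
Product: 21 (2S)-3-(tert-butyldimethylsilyloxy)-1-{5-[(2E)-3,7-dimethylocta-2,6-dien-1-yl]-2,4-bis(methoxymethoxy)phenyl}-2-[2-methoxy-4-(methoxymethoxy)phenyl]propan-1-one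
Conditions: Dess–Martin periodinane, CH2Cl2, 0 °C → rt
Reagents that add atoms: none
Why: Dess–Martin oxidation turns the benzylic alcohol into the aryl ketone under neutral, base-free conditions, so the now enolisable (S) centre and the trisubstituted olefins are untouched.

Step 12
Reactants: 21 (2S)-3-(tert-butyldimethylsilyloxy)-1-{5-[(2E)-3,7-dimethylocta-2,6-dien-1-yl]-2,4-bis(methoxymethoxy)phenyl}-2-[2-methoxy-4-(methoxymethoxy)phenyl]propan-1-one
Product: 22 (2S)-1-{5-[(2E)-3,7-dimethylocta-2,6-dien-1-yl]-2,4-dihydroxyphenyl}-3-hydroxy-2-(4-hydroxy-2-methoxyphenyl)propan-1-one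
Conditions: 1.25 M HCl in MeOH, THF co-solvent, 0 → 25 °C; NaHCO3 work-up
Reagents that add atoms: none
Why: Acid-catalysed acetal exchange and desilylation in methanol remove the three aryl MOM ethers and the primary TBS ether in one operation; temperature and time are kept low so that the geranyl chain does not cyclise and the α-aryl ketone does not enolise.

Step 13
Reactants: 22 (2S)-1-{5-[(2E)-3,7-dimethylocta-2,6-dien-1-yl]-2,4-dihydroxyphenyl}-3-hydroxy-2-(4-hydroxy-2-methoxyphenyl)propan-1-one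
Product: 23 (3S)-6-[(2E)-3,7-dimethylocta-2,6-dien-1-yl]-7-hydroxy-3-(4-hydroxy-2-methoxyphenyl)-2,3-dihydro-4H-chromen-4-one
Conditions: PPh3, DIAD, THF (0.01 M), 0 °C → rt
Reagents that add atoms: none
Why: Intramolecular Mitsunobu etherification: the primary alcohol is activated as its oxyphosphonium salt and displaced 6-exo-tet by the adjacent 2-OH under near-neutral conditions at high dilution, which closes the pyranone ring without touching the (S) centre; the two remote phenols cannot reach the electrophile.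

**Compound list**
1 | 4,6-dibromobenzene-1,3-diol | Oc1cc(O)c(Br)cc1Br | starting material
2 | 1,5-dibromo-2,4-bis(methoxymethoxy)benzene | COCOc1cc(OCOC)c(Br)cc1Br | intermediate
3 | (2E)-1-bromo-3,7-dimethylocta-2,6-diene (geranyl bromide) | CC(C)=CCC/C(C)=C/CBr | starting material
4 | [5-bromo-2,4-bis(methoxymethoxy)phenyl]lithium | COCOc1cc(OCOC)c(Br)cc1[Li] | intermediate
5 | 1-bromo-5-[(2E)-3,7-dimethylocta-2,6-dien-1-yl]-2,4-bis(methoxymethoxy)benzene | COCOc1cc(OCOC)c(C/C=C(\C)CCC=C(C)C)cc1Br | intermediate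
6 | ethyl (2S)-2-hydroxypropanoate (ethyl (S)-lactate) | C[C@H](O)C(=O)OCC | starting material
7 | 3-(methoxymethoxy)phenol | COCOc1cccc(O)c1 | starting material
8 | ethyl (2R)-2-[3-(methoxymethoxy)phenoxy]propanoate | C[C@@H](Oc1cccc(OCOC)c1)C(=O)OCC | intermediate
9 | ethyl (triphenylphosphoranylidene)acetate | CCOC(=O)C=P(c1ccccc1)(c1ccccc1)c1ccccc1 | starting material
10 | (2R)-2-[3-(methoxymethoxy)phenoxy]propanal | C[C@@H](Oc1cccc(OCOC)c1)C=O | intermediate
11 | ethyl (2E,4R)-4-[3-(methoxymethoxy)phenoxy]pent-2-enoate | C[C@@H](Oc1cccc(OCOC)c1)/C=C/C(=O)OCC | intermediate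
12 | (2E,4R)-4-[3-(methoxymethoxy)phenoxy]pent-2-en-1-ol | C[C@@H](Oc1cccc(OCOC)c1)/C=C/CO | intermediate
13 | tert-butyl(dimethyl){[(2E,4R)-4-[3-(methoxymethoxy)phenoxy]pent-2-en-1-yl]oxy}silane | C[C@@H](Oc1cccc(OCOC)c1)/C=C/CO[Si](C)(C)C(C)(C)C | intermediate
14 | (6R)-6-[(2S,3E)-1-(tert-butyldimethylsilyloxy)pent-3-en-2-yl]-3-(methoxymethoxy)cyclohexa-2,4-dien-1-one | C/C=C/[C@H](CO[Si](C)(C)C(C)(C)C)[C@H]1C=CC(OCOC)=CC1=O | intermediate
15 | 2-[(2S,3E)-1-(tert-butyldimethylsilyloxy)pent-3-en-2-yl]-5-(methoxymethoxy)phenol | C/C=C/[C@H](CO[Si](C)(C)C(C)(C)C)c1ccc(OCOC)cc1O | intermediate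
16 | tert-butyl{[(2S,3E)-2-[2-methoxy-4-(methoxymethoxy)phenyl]pent-3-en-1-yl]oxy}dimethylsilane | C/C=C/[C@H](CO[Si](C)(C)C(C)(C)C)c1ccc(OCOC)cc1OC | intermediate
17 | 3-{(1S)-2-(tert-butyldimethylsilyloxy)-1-[2-methoxy-4-(methoxymethoxy)phenyl]ethyl}-5-methyl-1,2,4-trioxolane (ring-carbon epimers) | CC1OOC(O1)[C@H](CO[Si](C)(C)C(C)(C)C)c1ccc(OCOC)cc1OC | intermediate
18 | (2S)-3-(tert-butyldimethylsilyloxy)-2-[2-methoxy-4-(methoxymethoxy)phenyl]propanal | O=C[C@H](CO[Si](C)(C)C(C)(C)C)c1ccc(OCOC)cc1OC | intermediate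
19 | {5-[(2E)-3,7-dimethylocta-2,6-dien-1-yl]-2,4-bis(methoxymethoxy)phenyl}lithium | COCOc1cc(OCOC)c(C/C=C(\C)CCC=C(C)C)cc1[Li] | intermediate
20 | (2S)-3-(tert-butyldimethylsilyloxy)-1-{5-[(2E)-3,7-dimethylocta-2,6-dien-1-yl]-2,4-bis(methoxymethoxy)phenyl}-2-[2-methoxy-4-(methoxymethoxy)phenyl]propan-1-ol (C1 epimers) | COCOc1cc(OCOC)c(C/C=C(\C)CCC=C(C)C)cc1C(O)[C@H](CO[Si](C)(C)C(C)(C)C)c1ccc(OCOC)cc1OC | intermediate
21 | (2S)-3-(tert-butyldimethylsilyloxy)-1-{5-[(2E)-3,7-dimethylocta-2,6-dien-1-yl]-2,4-bis(methoxymethoxy)phenyl}-2-[2-methoxy-4-(methoxymethoxy)phenyl]propan-1-one | COCOc1cc(OCOC)c(C/C=C(\C)CCC=C(C)C)cc1C(=O)[C@H](CO[Si](C)(C)C(C)(C)C)c1ccc(OCOC)cc1OC | intermediate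
22 | (2S)-1-{5-[(2E)-3,7-dimethylocta-2,6-dien-1-yl]-2,4-dihydroxyphenyl}-3-hydroxy-2-(4-hydroxy-2-methoxyphenyl)propan-1-one | Oc1cc(O)c(C/C=C(\C)CCC=C(C)C)cc1C(=O)[C@H](CO)c1ccc(O)cc1OC | intermediate
23 | (3S)-6-[(2E)-3,7-dimethylocta-2,6-dien-1-yl]-7-hydroxy-3-(4-hydroxy-2-methoxyphenyl)-2,3-dihydro-4H-chromen-4-one | COc1cc(O)ccc1[C@H]1COc2cc(O)c(C/C=C(\C)CCC=C(C)C)cc2C1=O | target

**Step count**
Total: 13 steps. Longest linear sequence: 11 steps (steps 3–13, from ethyl (S)-lactate); steps 1–2 make the aryl bromide that enters at step 10.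

**Three steps most likely to fail**

Step 7 (Claisen rearrangement). The meta-alkoxy ring can also react at the carbon between the two oxygens, and any leakage through the Z-olefin pathway lowers the ee. The fallback forms the same C–aryl bond by a copper-mediated anti-SN2' arylation, again with 1,3-transfer of the lactate centre but with the ring position fixed by a bromine. It sets out from 6 and comes back at 16. Compound 6 is protected with 4-methoxybenzyl trichloroacetimidate (cat. CSA) as ethyl (2S)-2-[(4-methoxybenzyl)oxy]propanoate F1. DIBAL-H at −78 °C and then ylide 9 give, through (2S)-2-[(4-methoxybenzyl)oxy]propanal F2, ethyl (2E,4S)-4-[(4-methoxybenzyl)oxy]pent-2-enoate F3. DIBAL-H gives (2E,4S)-4-[(4-methoxybenzyl)oxy]pent-2-en-1-ol F4, and TBSCl/imidazole gives tert-butyl{[(2E,4S)-4-[(4-methoxybenzyl)oxy]pent-2-en-1-yl]oxy}dimethylsilane F5. DDQ (CH2Cl2/pH 7 buffer) frees (2S,3E)-5-(tert-butyldimethylsilyloxy)pent-3-en-2-ol F6, which picolinic acid/DCC/DMAP converts into (2S,3E)-5-(tert-butyldimethylsilyloxy)pent-3-en-2-yl pyridine-2-carboxylate F7. Commercial 4-bromo-3-methoxyphenol and MOMCl give 1-bromo-2-methoxy-4-(methoxymethoxy)benzene F8, and magnesium in THF gives [2-methoxy-4-(methoxymethoxy)phenyl]magnesium bromide F9. With CuBr·SMe2 (THF, −40 → 0 °C), F9 attacks F7 at the γ-carbon anti to the picolinate and gives 16 with the (S) centre and the E-propenyl group.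

Step 10 (aryllithium addition). The hindered, basic aryllithium may enolise aldehyde 18 instead of adding, which costs material and risks epimerisation or β-elimination of silanolate. The fallback makes the ketone by a non-basic palladium-catalysed acyl coupling. It sets out from 18 (with 19) and comes back at 21, so 20 and step 11 are bypassed. Pinnick oxidation of 18 (NaClO2, NaH2PO4, 2-methyl-2-butene, t-BuOH/H2O) gives (2S)-3-(tert-butyldimethylsilyloxy)-2-[2-methoxy-4-(methoxymethoxy)phenyl]propanoic acid F10. 1-Chloro-N,N,2-trimethylprop-1-en-1-amine (CH2Cl2, 0 °C) converts it without base into (2S)-3-(tert-butyldimethylsilyloxy)-2-[2-methoxy-4-(methoxymethoxy)phenyl]propanoyl chloride F11. Aryllithium 19 is transmetallated with ZnCl2 to chlorido{5-[(2E)-3,7-dimethylocta-2,6-dien-1-yl]-2,4-bis(methoxymethoxy)phenyl}zinc F12, and Negishi acylation of F11 with F12 (Pd(PPh3)4 5 mol %, THF, 0 °C → rt) gives 21.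

Step 13 (Mitsunobu ring closure). With three free phenols the closure may be diverted to intermolecular ethers of the acidic 4-OH, and step 12, which feeds it, exposes the open-chain ketone to acid for hours. The betaine may also dehydrate the β-hydroxy ketone to the α-methylene ketone, whose oxa-Michael closure would give racemic product; the fallback does not cure that, and only dilution and low temperature limit it. The fallback closes the ring before the full unmasking, so that a single phenol is free in the Mitsunobu step. It sets out from 21 and comes back at 23. Brief treatment of 21 with dilute HCl in MeOH at 0 °C removes only the TBS ether and the MOM group chelated to the carbonyl, giving (2S)-1-{5-[(2E)-3,7-dimethylocta-2,6-dien-1-yl]-2-hydroxy-4-(methoxymethoxy)phenyl}-3-hydroxy-2-[2-methoxy-4-(methoxymethoxy)phenyl]propan-1-one F13. PPh3/DIAD (THF, 0 °C) closes it to (3S)-6-[(2E)-3,7-dimethylocta-2,6-dien-1-yl]-3-[2-methoxy-4-(methoxymethoxy)phenyl]-7-(methoxymethoxy)-2,3-dihydro-4H-chromen-4-one F14. The two remaining MOM ethers are then removed by short acetal exchange (methanolic HCl, 0 °C → rt) to give 23.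

**Further compounds**
F1 | step 7 | ethyl (2S)-2-[(4-methoxybenzyl)oxy]propanoate | C[C@H](OCc1ccc(OC)cc1)C(=O)OCC
F2 | step 7 | (2S)-2-[(4-methoxybenzyl)oxy]propanal | C[C@H](OCc1ccc(OC)cc1)C=O
F3 | step 7 | ethyl (2E,4S)-4-[(4-methoxybenzyl)oxy]pent-2-enoate | C[C@H](OCc1ccc(OC)cc1)/C=C/C(=O)OCC
F4 | step 7 | (2E,4S)-4-[(4-methoxybenzyl)oxy]pent-2-en-1-ol | C[C@H](OCc1ccc(OC)cc1)/C=C/CO
F5 | step 7 | tert-butyl{[(2E,4S)-4-[(4-methoxybenzyl)oxy]pent-2-en-1-yl]oxy}dimethylsilane | C[C@H](OCc1ccc(OC)cc1)/C=C/CO[Si](C)(C)C(C)(C)C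
F6 | step 7 | (2S,3E)-5-(tert-butyldimethylsilyloxy)pent-3-en-2-ol | C[C@H](O)/C=C/CO[Si](C)(C)C(C)(C)C
F7 | step 7 | (2S,3E)-5-(tert-butyldimethylsilyloxy)pent-3-en-2-yl pyridine-2-carboxylate | C[C@H](OC(=O)c1ccccn1)/C=C/CO[Si](C)(C)C(C)(C)C
F8 | step 7 | 1-bromo-2-methoxy-4-(methoxymethoxy)benzene | COCOc1ccc(Br)c(OC)c1
F9 | step 7 | [2-methoxy-4-(methoxymethoxy)phenyl]magnesium bromide | COCOc1ccc([Mg]Br)c(OC)c1
F10 | step 10 | (2S)-3-(tert-butyldimethylsilyloxy)-2-[2-methoxy-4-(methoxymethoxy)phenyl]propanoic acid | OC(=O)[C@H](CO[Si](C)(C)C(C)(C)C)c1ccc(OCOC)cc1OC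
F11 | step 10 | (2S)-3-(tert-butyldimethylsilyloxy)-2-[2-methoxy-4-(methoxymethoxy)phenyl]propanoyl chloride | ClC(=O)[C@H](CO[Si](C)(C)C(C)(C)C)c1ccc(OCOC)cc1OC
F12 | step 10 | chlorido{5-[(2E)-3,7-dimethylocta-2,6-dien-1-yl]-2,4-bis(methoxymethoxy)phenyl}zinc | COCOc1cc(OCOC)c(C/C=C(\C)CCC=C(C)C)cc1[Zn]Cl
F13 | step 13 | (2S)-1-{5-[(2E)-3,7-dimethylocta-2,6-dien-1-yl]-2-hydroxy-4-(methoxymethoxy)phenyl}-3-hydroxy-2-[2-methoxy-4-(methoxymethoxy)phenyl]propan-1-one | Oc1cc(OCOC)c(C/C=C(\C)CCC=C(C)C)cc1C(=O)[C@H](CO)c1ccc(OCOC)cc1OC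
F14 | step 13 | (3S)-6-[(2E)-3,7-dimethylocta-2,6-dien-1-yl]-3-[2-methoxy-4-(methoxymethoxy)phenyl]-7-(methoxymethoxy)-2,3-dihydro-4H-chromen-4-one | COc1cc(OCOC)ccc1[C@H]1COc2cc(OCOC)c(C/C=C(\C)CCC=C(C)C)cc2C1=O
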